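Turn the substrate charge first. By hand, a loss first order in substrate leaves the percent curves where they are at any charge. The runs agree within scatter: at 120 min, other capture product reads 81% in larch and 80% in birch. Turn the second nucleophile next. The flask holds 5.00 equivalents, so I treat the loss of substrate as pseudo-first-order, but both runs hold the charge at 2 M, and no reading tests it. Turn the solid last. Both runs hold it at 0.44 M, and none is in solution at the start.

| flask | substrate | second nucleophile | solid first nucleophile | remark | time |
|---|---|---|---|---|---|
| larch | 0.56 M | 2 M | 0.44 M | run made earlier |  |
| birch | 0.88 M | 2 M | 0.44 M | run made earlier |  |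
| flask | 0.40 M | 2.00 M | 0.440 M |  | 3.0 h |

- larch (time / min: other capture product / %, target / %): 10.0: 19, 1; 25.0: 41, 4; 50.0: 61, 3; 80.0: 74, 3; 120: 81, 4
- birch (time / min: other capture product / %, target / %): 8.00: 19, 0; 15.0: 29, 0; 30.0: 46, 0; 60.0: 65, 3; 120: 80, 4

(scatter of a reading: 1.5 percentage points)

1. ratio of other capture product to target at 1.5 min
2. ratio of other capture product to target at 3.0 h

From the larch readings at 25.0 min, I get a first-order constant for the loss of substrate, k = 0.0239 min⁻¹. With it I reckon the area under the [substrate] curve of the flask, taken to the end of the loss, at 1000 M·s. This is charge over k, and I call it the substrate load. Larch has 1410 M·s. The larch readings leave 15.0% of the charge unaccounted for at 120 min, and k puts 5.68% of the charge down as substrate. I guess the rest is target lost by meeting substrate, a loss that grows with load. The flask's load is smaller than larch's, so I expect its late ratio below the larch reading of 20.2. The target readings lie too near their scatter of 1.5 percentage points to show this between larch and birch. The load says nothing about the early ratio.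

The forecast gives 200 (60 to 800) and 19 (14 to 28), holding that the flask “should behave much like larch”, where I expect a lower late ratio.

The flask gives 196 at 1.5 min and 14.0 at 3.0 h.

    substrate ⇌ intermediate (K = 0.00258, k = 5.29 × 10⁻⁴ s⁻¹)
    first nucleophile + intermediate → target (k = 0.825 L mol⁻¹ s⁻¹)
    second nucleophile + intermediate → other capture product (k = 0.316 L mol⁻¹ s⁻¹)
    substrate + target → side product (k = 0.00221 L mol⁻¹ s⁻¹)
    solid first nucleophile ⇌ first nucleophile, rate k5*(cs5 - [first nucleophile]) while solid is left; crystals form when [first nucleophile] > cs5 (solubility = 0.190 M, k = 4.75 × 10⁻⁴ s⁻¹)

At 3.0 h, the flask's load of 1000 M·s stands beside 9.73% side product, each percentage of it counting as two of substrate. The neighbour flask with 0.68 M of substrate has a load of 1710 M·s, and proportion to the load gives 16.6% side product. It holds 12.8%, with a ratio of 18.3 at 3.0 h: the direction holds, and the proportion overshoots.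

(All runs come from a simulation for substances that don't exist; noise was put on by code.)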